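## Retrosynthesis

- The target comes from global debenzylation of tri-O-benzyl diol **11**, which in turn comes from reducing the ester of syn-hydroxy ester **10**.
- **Key step:** Ru-TsDPEN asymmetric transfer hydrogenation with dynamic kinetic resolution (ATH-DKR) of racemic α-aryloxy-β-ketoester **9** sets C7'' and C8'' (threo = syn) in one operation. The aryl ether is already in place, so no SN2 is needed at a stereocentre.
- **9** comes from Rh(II)-carbenoid O–H insertion of diazoketoester **8** into the 4'-OH of 5,7-di-O-benzyltricin **5**, which forms the Ar–O–C8'' bond.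
- Ring order: the flavone C-ring is formed first (Claisen–Schmidt, then I2/DMSO oxidative cyclisation). The β-O-4 ether and both stereocentres come afterwards.

**Assumptions**
- The target is the threo isomer. (7''S,8''S) with OAr at C8'' corresponds to threo/syn; the SMILES was checked for this.
- Syn-selective DKR-ATH precedent for α-alkoxy-β-ketoesters extends to this α-aryloxy substrate.
- (R,R)-TsDPEN-Ru gives the 3S carbinol for this aryl ketone, because the adjacent CH(OAr) carbon outranks the aryl group in CIP priority.

## Route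

**Step 1**
Reactants: **1** 2,4,6-trihydroxyacetophenone
Product: **2** 4,6-bis(benzyloxy)-2-hydroxyacetophenone
Conditions: BnBr (2.1 equiv), K2CO3, KI (cat.), acetone, reflux
Reagents that add atoms: benzyl bromide, BrCc1ccccc1
Why: The 2-OH is chelated to the carbonyl and stays unreacted, so Williamson O-benzylation occurs at the two free phenols (4-OH and 6-OH).

**Step 2**
Reactants: **2**; **3** syringaldehyde (4-hydroxy-3,5-dimethoxybenzaldehyde)
Product: **4** (E)-1-[4,6-bis(benzyloxy)-2-hydroxyphenyl]-3-(4-hydroxy-3,5-dimethoxyphenyl)prop-2-en-1-one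
Conditions: 50% aq. KOH, EtOH, rt, 48 h; then HCl workup
Reagents that add atoms: none
Why: Claisen–Schmidt aldol condensation; the aldehyde's free phenol is tolerated as its phenoxide, with excess base compensating for the slower reaction.

**Step 3**
Reactants: **4**
Product: **5** 5,7-di-O-benzyltricin (5,7-bis(benzyloxy)-2-(4-hydroxy-3,5-dimethoxyphenyl)-4H-chromen-4-one)
Conditions: I2 (0.2 equiv), DMSO, 130 °C, 2 h
Reagents that add atoms: none
Why: I2/DMSO oxidative cyclisation of a 2'-hydroxychalcone (oxa-Michael, then iodination/elimination) forms the flavone, and the benzyl ethers survive.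

**Step 4**
Reactants: **6** 4'-(benzyloxy)acetophenone
Product: **7** methyl 3-[4-(benzyloxy)phenyl]-3-oxopropanoate
Conditions: NaH, (MeO)2CO, THF, reflux
Reagents that add atoms: dimethyl carbonate, COC(=O)OC
Why: Claisen-type methoxycarbonylation of the ketone enolate; the product is driven forward as its stabilised β-ketoester enolate.

**Step 5**
Reactants: **7**
Product: **8** methyl 3-[4-(benzyloxy)phenyl]-2-diazo-3-oxopropanoate
Conditions: p-ABSA, DBU, MeCN, 0 °C to rt
Reagents that add atoms: p-acetamidobenzenesulfonyl azide, CC(=O)Nc1ccc(S(=O)(=O)N=[N+]=[N-])cc1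
Why: Regitz diazo transfer to the active methylene.

**Step 6**
Reactants: **5**; **8**
Product: **9** methyl 2-{4-[5,7-bis(benzyloxy)-4-oxochromen-2-yl]-2,6-dimethoxyphenoxy}-3-[4-(benzyloxy)phenyl]-3-oxopropanoate (racemic at C2)
Conditions: Rh2(OAc)4 (1 mol%), 1,2-dichloroethane, 60 °C; **8** (1.5 equiv) added slowly over 2 h
Reagents that add atoms: none (both partners are reactants)
Why: An acceptor/acceptor Rh-carbenoid inserts into the only free OH (the 4'-OH, since 5-OH and 7-OH are benzylated) by O–H insertion. This builds the aryl ether C–O bond without needing SN2 at a stereocentre. The α-stereocentre is racemic and is set in the next step.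

**Step 7**
Reactants: **9**
Product: **10** methyl (2R,3S)-2-{4-[5,7-bis(benzyloxy)-4-oxochromen-2-yl]-2,6-dimethoxyphenoxy}-3-[4-(benzyloxy)phenyl]-3-hydroxypropanoate (syn)
Conditions: RuCl[(R,R)-TsDPEN](p-cymene) (2 mol%), HCO2H/Et3N 5:2, CH2Cl2, 35 °C, 24 h
Reagents that add atoms: none (formate is only the hydride source)
Why: Noyori-Ikariya ATH with DKR; Et3N racemises the very acidic C2–H through the enol. The (R,R) catalyst reduces one ketone face, set by CH/π contact with the aryl ring, to give 3S, and the faster-reacting C2 enantiomer gives 2R with syn (threo) selectivity.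
Proposed new method: Extension of DKR-ATH of α-alkoxy-β-ketoesters to an α-(flavonoid-aryloxy) substrate. The mechanistic reasoning is that the outer-sphere bifunctional Ru–H transfer is chemoselective for the highly electrophilic, chelating β-ketoester carbonyl over the vinylogous-ester flavone, and the acidic α-H allows fast racemisation. The closest known reaction is Ru-TsDPEN DKR-ATH of α-alkoxy/α-amido β-ketoesters.

**Step 8**
Reactants: **10**
Product: **11** (7''S,8''S)-5,7,4''-tri-O-benzyl tricin-4'-O-(7'',9''-dihydroxy-8''-oxy-phenylpropane) (tri-O-benzyl diol)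
Conditions: LiBH4 (2 equiv), THF, 0 °C to rt, 3 h
Reagents that add atoms: none (hydride only)
Why: Ester-to-primary alcohol reduction is faster for the α-alkoxy ester than for anything else in the molecule. The flavone and benzyl ethers are tolerated at 0 °C to rt, and the stereocentres are not touched; the C2 descriptor changes from R to S only because of CIP priority changes.

**Step 9**
Reactants: **11**
Product: **12** target, (−)-(7''S,8''S)-4'',5,7-trihydroxy-3',5'-dimethoxy-4',8''-oxyflavonolignan-7'',9''-diol
Conditions: H2 (1 atm), 10% Pd/C, EtOAc/MeOH 1:1, rt, 3 h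
Reagents that add atoms: none (H2 only)
Why: Hydrogenolysis removes all three O-benzyl groups; the flavone C2=C3 and the benzylic alcohol survive short, neutral, 1 atm conditions, as in catecholamine and lignin-model debenzylations.

## Compound list

| # | Name | SMILES | Role |
|---|---|---|---|
| 1 | 2,4,6-trihydroxyacetophenone | CC(=O)c1c(O)cc(O)cc1O | starting material |
| 2 | 4,6-bis(benzyloxy)-2-hydroxyacetophenone | CC(=O)c1c(O)cc(OCc2ccccc2)cc1OCc1ccccc1 | intermediate |
| 3 | syringaldehyde | COc1cc(C=O)cc(OC)c1O | starting material |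
| 4 | chalcone (E) | COc1cc(/C=C/C(=O)c2c(O)cc(OCc3ccccc3)cc2OCc2ccccc2)cc(OC)c1O | intermediate |
| 5 | 5,7-di-O-benzyltricin | COc1cc(-c2cc(=O)c3c(OCc4ccccc4)cc(OCc4ccccc4)cc3o2)cc(OC)c1O | intermediate |
| 6 | 4'-(benzyloxy)acetophenone | CC(=O)c1ccc(OCc2ccccc2)cc1 | starting material |
| 7 | methyl 3-[4-(benzyloxy)phenyl]-3-oxopropanoate | COC(=O)CC(=O)c1ccc(OCc2ccccc2)cc1 | intermediate |
| 8 | methyl 3-[4-(benzyloxy)phenyl]-2-diazo-3-oxopropanoate | COC(=O)C(=[N+]=[N-])C(=O)c1ccc(OCc2ccccc2)cc1 | intermediate |
| 9 | α-aryloxy-β-ketoester (racemic) | COc1cc(-c2cc(=O)c3c(OCc4ccccc4)cc(OCc4ccccc4)cc3o2)cc(OC)c1OC(C(=O)OC)C(=O)c1ccc(OCc2ccccc2)cc1 | intermediate |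
| 10 | syn-hydroxy ester (2R,3S) | COc1cc(-c2cc(=O)c3c(OCc4ccccc4)cc(OCc4ccccc4)cc3o2)cc(OC)c1O[C@@H](C(=O)OC)[C@@H](O)c1ccc(OCc2ccccc2)cc1 | intermediate |
| 11 | tri-O-benzyl diol (7''S,8''S) | COc1cc(-c2cc(=O)c3c(OCc4ccccc4)cc(OCc4ccccc4)cc3o2)cc(OC)c1O[C@@H](CO)[C@@H](O)c1ccc(OCc2ccccc2)cc1 | intermediate |
| 12 | target | COc1cc(-c2cc(=O)c3c(O)cc(O)cc3o2)cc(OC)c1O[C@@H](CO)[C@@H](O)c1ccc(O)cc1 | target |

## Totals

- Total steps: 9.
- Longest linear sequence: 7 (steps 1, 2, 3, 6, 7, 8, 9, from **1**).

## Three steps most likely to fail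

1. **Step 7, ATH-DKR.** Syn/anti selectivity, ee, or flavone chemoselectivity may be poor with this bulky 2,6-dimethoxyphenoxy substrate. Fallback: screen ketoreductases (KRED) for enzymatic DKR of **9**, which changes the catalyst class. A KRED that delivers the (2R,3S) syn isomer would give the same **10**.
2. **Step 6, Rh-carbenoid O–H insertion into the hindered 4'-OH flanked by two OMe groups.** Carbene dimerisation or C–H functionalisation may compete. Fallback: α-brominate **7** (NBS) and displace the bromide with the phenoxide of **5** (Cs2CO3, DMF) to give **9** by SN2, which avoids the carbenoid altogether.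
3. **Step 9, global hydrogenolysis.** The C7'' benzylic alcohol or the flavone C2=C3 may be over-reduced. Fallback: redo the route with a 4''-O-TBS ketoester (**7**) and a 5,7-di-O-MOM flavone in place of the benzyl ethers. The final deprotection would then be TBAF/AcOH followed by mild HCl/MeOH, so no hydrogenolysis is involved.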